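The target is the monoacetate of an anti-1,3-diol on a 1,7-diarylheptane whose C1 is benzylic. Tying O5 to C1 turns C1–C5 and O5 into an all-cis 2-aryl-oxane in which the C3 acetate sits on ring C4. One Lewis-acid-promoted three-component Prins cyclisation builds that oxane from an (R)-homoallylic alcohol (C2–C7 with its benzyl-protected aryl ring), a carbonate-masked 4-hydroxybenzaldehyde (C1) and acetic acid. It forms O5–C1, C1–C2 and C3–OAc while a chair relays the C5 configuration to C3. A single hydrogenolysis then strips both benzyl-type groups and severs the sacrificial benzylic C1–O5 bond, releasing the C5 hydroxyl.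

Key step: step 4

Remarks
- Locants: chain atoms carry heptane locants C1–C7 (C1 on the aryl ring delivered by the aldehyde); in ring compounds oxane C2 = chain C1, oxane C4 = chain C3, oxane C6 = chain C5.
- The parent (3R,5R)-diol is C2-symmetric, so its two carbinol oxygens are homotopic and 1,3-acetyl migration in the target is degenerate.
- Assumption: the (S)-configured ligands named in step 2 and in its fallback are taken to give the (R)-carbinol from an unbranched aliphatic substrate; the configuration of 5 is to be confirmed by Mosher ester analysis before step 4, and the antipodal ligand is used if the sense is opposite.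
- In step 4 boron trifluoride etherate is a promoter outside the balanced equation; water is the only co-product.

Step 1
Reactants: 1 3-(4-hydroxyphenyl)propan-1-ol
Product: 2 3-[4-(benzyloxy)phenyl]propan-1-ol
Conditions: BnBr, K2CO3, acetone, reflux
Reagents that add atoms: benzyl bromide, BrCc1ccccc1
Why: Williamson ether synthesis in which carbonate deprotonates only the phenol, so the phenoxide is benzylated while the primary alcohol stays free for step 2.

Step 2
Reactants: 2 3-[4-(benzyloxy)phenyl]propan-1-ol; 3 allyl acetate
Product: 5 (R)-1-[4-(benzyloxy)phenyl]hex-5-en-3-ol, via 3-[4-(benzyloxy)phenyl]propanal 4 (not isolated)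
Conditions: [Ir(cod)Cl]2 (cat.), (S)-Cl,MeO-BIPHEP (cat.), 4-chloro-3-nitrobenzoic acid (cat.), Cs2CO3 (cat.), allyl acetate (excess), THF, 100 °C, sealed tube
Reagents that add atoms: none
Why: Krische iridium-catalysed transfer-hydrogenative carbonyl allylation, in which the cyclometallated π-allyliridium C,O-benzoate dehydrogenates 2 to aldehyde 4 and adds its allyl ligand to that aldehyde through a closed chair transition state inside the C2-symmetric bisphosphine pocket, which should set the C5 carbinol as (R) by catalyst control.

Step 3
Reactants: 6 4-hydroxybenzaldehyde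
Product: 7 benzyl 4-formylphenyl carbonate
Conditions: CbzCl, K2CO3, acetone, 0 °C to rt
Reagents that add atoms: benzyl chloroformate, O=C(Cl)OCc1ccccc1
Why: Base-mediated O-acylation of a phenol with a chloroformate (carbonate formation), in which the aldehyde is a spectator and the benzyl carbonate both lowers the donor power of the ring and is removable by hydrogenolysis.

Step 4
Reactants: 5 (R)-1-[4-(benzyloxy)phenyl]hex-5-en-3-ol; 7 benzyl 4-formylphenyl carbonate; 8 acetic acid
Product: 11 (2R,4S,6R)-2-{4-[(benzyloxycarbonyl)oxy]phenyl}-6-{2-[4-(benzyloxy)phenyl]ethyl}oxan-4-yl acetate (all-cis), via (E)-oxocarbenium ion 9 (not isolated), via oxan-4-yl cation 10 (not isolated)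
Conditions: BF3·OEt2, AcOH (large excess), CH2Cl2, 0 °C to rt
Reagents that add atoms: none
Why: Prins cyclisation with carboxylate capture, a known three-component entry to all-cis 4-acyloxy-2,6-disubstituted oxanes: BF3 drives condensation of the carbinol oxygen of 5 with the formyl group of 7 to the (E)-oxocarbenium ion 9 (O5–C1), the vinyl CH2 terminus then adds to the cationic carbon (C1–C2), and the oxan-4-yl cation 10 takes up acetic acid 8 (C3–OAc). The single ring closes in a 6-endo-trig cation–olefin mode through a chair-like transition state. Oxane C2 is controlled by the resident stereocentre at oxane C6 (chain C5), since the chair built on the (E)-oxocarbenium ion carries both the 2-arylethyl and the aryl substituent equatorially; oxane C4 is controlled by equatorial approach of the nucleophile to the chair cation, so the all-cis (2R,4S,6R) isomer, with C3–OAc anti to C5–O in the open chain, should result. The step needs all-cis diastereoselectivity, conservation of the C5 configuration and acetate rather than fluoride capture: a 2-oxonia-Cope shift would trade an aryl-conjugated oxocarbenium ion for a non-conjugated one and is therefore uphill, the carbonate keeps the new benzylic C–O bond from ionising, and acetic acid in large excess should outcompete fluoride. The benzyloxyphenyl ring of 5 cannot trap 9, because an oxa-Pictet–Spengler closure would require a seven-membered ring at a position meta to the ether oxygen, and the benzyl ether and benzyl carbonate tolerate BF3·OEt2 when no soft nucleophile is present.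

Step 5
Reactants: 11 (2R,4S,6R)-2-{4-[(benzyloxycarbonyl)oxy]phenyl}-6-{2-[4-(benzyloxy)phenyl]ethyl}oxan-4-yl acetate
Product: 13 (3R,5R)-5-hydroxy-1,7-bis(4-hydroxyphenyl)heptan-3-yl acetate, via ring-intact bisphenol oxane 12 (not isolated)
Conditions: H2 (3–4 bar), Pd(OH)2/C, EtOAc–AcOH, rt
Reagents that add atoms: none
Why: Heterogeneous catalytic hydrogenolysis, in which the benzyl ether and the benzyl carbonate (with loss of CO2) should be cleaved first to give 12, whose ring benzylic C2–O1 bond, now activated by the para-hydroxyl group and by acid, is then reduced to a CH2 group and frees the C5 hydroxyl; the two remaining stereocentres lie outside the reacting bonds and acetyl migration in 13 would be degenerate.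

Compound list
1 | 3-(4-hydroxyphenyl)propan-1-ol | OCCCc1ccc(O)cc1 | starting material
2 | 3-[4-(benzyloxy)phenyl]propan-1-ol | OCCCc1ccc(OCc2ccccc2)cc1 | intermediate
3 | allyl acetate (prop-2-en-1-yl acetate) | C=CCOC(C)=O | starting material
4 | 3-[4-(benzyloxy)phenyl]propanal (not isolated in step 2) | O=CCCc1ccc(OCc2ccccc2)cc1 | intermediate
5 | (R)-1-[4-(benzyloxy)phenyl]hex-5-en-3-ol | C=CC[C@H](O)CCc1ccc(OCc2ccccc2)cc1 | intermediate
6 | 4-hydroxybenzaldehyde | O=Cc1ccc(O)cc1 | starting material
7 | benzyl 4-formylphenyl carbonate | O=Cc1ccc(OC(=O)OCc2ccccc2)cc1 | intermediate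
8 | acetic acid | CC(=O)O | starting material
9 | (E)-oxocarbenium ion, {(3R)-1-[4-(benzyloxy)phenyl]hex-5-en-3-yl}{(E)-4-[(benzyloxycarbonyl)oxy]benzylidene}oxonium (not isolated) | C=CC[C@H](/[O+]=C/c1ccc(OC(=O)OCc2ccccc2)cc1)CCc1ccc(OCc2ccccc2)cc1 | intermediate
10 | oxan-4-yl cation, 2-{4-[(benzyloxycarbonyl)oxy]phenyl}-6-{2-[4-(benzyloxy)phenyl]ethyl}oxan-4-ylium with the aryl and arylethyl groups cis (not isolated) | [CH+]1C[C@H](c2ccc(OC(=O)OCc3ccccc3)cc2)O[C@H](CCc2ccc(OCc3ccccc3)cc2)C1 | intermediate
11 | (2R,4S,6R)-2-{4-[(benzyloxycarbonyl)oxy]phenyl}-6-{2-[4-(benzyloxy)phenyl]ethyl}oxan-4-yl acetate (all-cis) | CC(=O)O[C@@H]1C[C@H](c2ccc(OC(=O)OCc3ccccc3)cc2)O[C@H](CCc2ccc(OCc3ccccc3)cc2)C1 | intermediate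
12 | (2R,4S,6R)-2-(4-hydroxyphenyl)-6-[2-(4-hydroxyphenyl)ethyl]oxan-4-yl acetate (all-cis; not isolated in step 5) | CC(=O)O[C@@H]1C[C@H](c2ccc(O)cc2)O[C@H](CCc2ccc(O)cc2)C1 | intermediate
13 | (3R,5R)-5-hydroxy-1,7-bis(4-hydroxyphenyl)heptan-3-yl acetate | CC(=O)O[C@H](CCc1ccc(O)cc1)C[C@H](O)CCc1ccc(O)cc1 | target

Total step count: 5
Longest linear sequence: 4 steps (steps 1, 2, 4, 5)

Steps most likely to fail

Step 4. The oxan-4-yl cation may be captured by fluoride instead of acetate, allyl transfer through oxonia-Cope equilibration may erode the C5 configuration, or oxocarbenium formation may be slow enough that the alcohol is simply O-acetylated. The fallback gives up the ring relay and sets the anti-1,3 relationship by an Evans–Tishchenko reduction; it sets out from 5 and comes back at 13. Wacker oxidation of the terminal alkene of 5 (PdCl2 cat., CuCl, O2, DMF–H2O) should give (R)-6-[4-(benzyloxy)phenyl]-4-hydroxyhexan-2-one F1. Its alkoxide–enolate dianion (LDA, 2.2 equiv, THF, −78 °C) is alkylated at the methyl terminus with 4-(benzyloxy)benzyl bromide to give (R)-1,7-bis[4-(benzyloxy)phenyl]-5-hydroxyheptan-3-one F2. Samarium diiodide-catalysed reaction with acetaldehyde (THF, −10 °C) then delivers hydride intramolecularly within the samarium-bound hemiacetal, so the ketone should become the anti carbinol while the original hydroxyl becomes the acetate, giving (3R,5R)-1,7-bis[4-(benzyloxy)phenyl]-5-hydroxyheptan-3-yl acetate F3. Hydrogenolysis of the two benzyl ethers (H2, Pd/C, EtOAc) returns to target 13.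

Step 5. Hydrogenolysis may stall once the benzyl ether and carbonate are gone, leaving the ring benzylic C–O bond intact, and more forcing conditions may begin to saturate the phenol rings. The fallback replaces catalytic C–O hydrogenolysis by ionic hydrogenation; it sets out from 12 and comes back at 13. The hydrogenolysis of 11 is run deliberately mild (H2 1 atm, Pd/C, EtOAc) and 12 is isolated. Treatment with Et3SiH and CF3CO2H in CH2Cl2 at 0 °C should then protonate the ring oxygen, ionise the C2–O1 bond to a 4-hydroxybenzyl (quinone-methide-like) cation and reduce it by hydride transfer from silicon. A mild bicarbonate work-up removes any trifluoroacetate ester. This fallback makes no compound outside the list.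

Step 2. Conversion of the unactivated aliphatic alcohol may be incomplete, or enantioselectivity may be insufficient or of the opposite sense. The fallback moves the allylation to the aldehyde oxidation level with a chiral Lewis acid; it sets out from 2 and comes back at 5. Oxidation of 2 with TEMPO (cat.) and PhI(OAc)2 in CH2Cl2 gives aldehyde 4, now isolated. Keck allylation (allyltributylstannane, (S)-BINOL/Ti(OiPr)4 cat., 4 Å MS, CH2Cl2, −20 °C) should then give 5 by catalyst-controlled addition to one aldehyde face. This fallback makes no compound outside the list.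

Further compounds
F1 | step 4 | (R)-6-[4-(benzyloxy)phenyl]-4-hydroxyhexan-2-one | CC(=O)C[C@H](O)CCc1ccc(OCc2ccccc2)cc1
F2 | step 4 | (R)-1,7-bis[4-(benzyloxy)phenyl]-5-hydroxyheptan-3-one | O=C(CCc1ccc(OCc2ccccc2)cc1)C[C@H](O)CCc1ccc(OCc2ccccc2)cc1
F3 | step 4 | (3R,5R)-1,7-bis[4-(benzyloxy)phenyl]-5-hydroxyheptan-3-yl acetate | CC(=O)O[C@H](CCc1ccc(OCc2ccccc2)cc1)C[C@H](O)CCc1ccc(OCc2ccccc2)cc1
F0 | step 5 | none | none
F0 | step 2 | none | none
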